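Readings and results stem from a simulated flask with constants of no real substance; scatter was added.

In a one-step world whose rate follows c(catalyst), target at equal time and small turnover would grow by the catalyst ratio, which from the violet run to the amber run is 1.48. Amber is the asked flask, and the two charges differ in nothing else.

common to all: starting material 0.80 M; gas phase 200 mM (held)
- amber: catalyst 80 mM; the very flask that is asked about, followed so far
- violet: catalyst 54 mM; run made earlier
- flask: catalyst 80 mM; time 1.5 h

| amber: time / min | amber: target / % | violet: time / min | violet: target / % |
|---|---|---|---|
| 1.33 | 0.4 | 10.0 | 6.1 |
| 3.00 | 1.5 | 20.0 | 15.2 |
| 8.00 | 5.4 | 25.0 | 20.2 |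
| 20.0 | 18.3 | 40.0 | 29.4 |

(standard deviation of a reading: 1 percentage point)

- at the start none of the gas phase is in solution

- summer: doubling the amount of catalyst, all else as stated
- dawn: doubling the saturation concentration of gas phase, all else as stated
- autumn: doubling the transfer coefficient of the gas phase, all else as stated

1. how much target there is at 1.5 h, in percent of the starting material charged
2. concentration of dissolved gas in solution at 50 min, in percent of saturation
3. the change that raises the amount of target at 1.5 h, in percent of the starting material charged most ("none" if none brings more than 2 percentage points) (summer / dawn / autumn / none)
4. amount of target at 1.5 h, in percent of the starting material charged, after autumn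

At 20.0 min amber holds 18.3 % of target and violet 15.2 %, a ratio of 1.20, which is less than the catalyst ratio. The logarithm of the first ratio over that of the second gives 0.472: this is the catalyst leverage, the power of c(catalyst) that target follows between these two runs at that time. It is read off two readings, each scattering by 1 percentage point.

A leverage below one speaks against a single catalysed rate-limiting step. No gas is in solution at the start and the crossing of gas phase into solution is set up alike in both runs, so my reckoning takes that crossing as a second brake beside the catalysed step.

My own reckoning takes violet's last reading as the large thing and the catalyst change as the correction: 29.4 % at 40.0 min becomes 35.4 % for amber. It stops at that time. In a repeat, the ratio of the two curves at equal time is the thing to watch.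

The forecast holds that “the run is mostly transfer-limited early”. It gives 58 % (49 % to 68 %) of target at 1.5 h, and 55 % (38 % to 75 %) of saturation at 50 min. It names dawn as the best change and expects 74 % (62 % to 87 %) after autumn.

The flask gives 59.6 % of target at 1.5 h and dissolved gas at 63.2 % of saturation at 50 min. The best change is dawn, with a gain of 11 points, and autumn gives 64.0 %. Beside the target, the flask holds 21.0 % of isomer of the product at 1.50 h. The leverage had carried violet's last reading to 35.4 % for amber, and the computed flask at that time stands at 35.4 %.

    target ⇌ isomer of the product (K = 0.360, k = 0.0880 /min)
    gas phase ⇌ dissolved gas, rate k2*(csat - [dissolved gas]) (kL = 0.110 /min)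
    starting material + dissolved gas + catalyst ⇌ catalyst + target (K = 45.0 /M, k = 2.40 /M²/min)

A neighbour flask with 0.020 M of catalyst, stopped at 1.5 h, gets from the leverage 30.9 % of target. The computed neighbour holds 33.8 %.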